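The route rests on the cyclohexene that forms ring B: its C6=C7 double bond sits between four contiguous stereocentres (C5, C8, C9, C10), and the C5–C10 bond is also part of ring A, which is the pattern left behind by a Diels–Alder reaction within one chain. Cutting C5–C10 and C8–C9 leads back to an achiral trienal: a four-carbon tether (C1–C4, gem-dimethyl at C4) joins an E 3-methyl enal (C9=C10) to an E,Z-diene (C5–C8) carrying C17 as a silyloxymethyl group. One catalytic, enantioselective cycloaddition then closes rings A and B and sets all four stereocentres. The C12–C16 side chain is added afterwards by B-alkyl Suzuki coupling.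

Key step: step 8

Remark: atoms carry labdane numbers (ring A C1–C5 and C10, ring B C5–C10, side chain C11–C16 on C9, C17 on C8, C20 on C10); compounds 1, 3, 6 and 14 are taken as catalogue chemicals.

Design note: each of the three olefin geometries of trienal 11 is installed by a geometry-defining reaction (Takai olefination, alkyne cis-reduction, retentive coupling of an E-enol triflate), because any geometric impurity would reappear as a diastereomer after step 8. C17 stays at the alcohol level as a TBS ether so that the diene remains electron-rich.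

Step 1
Reactants: 1 2,2-dimethylpent-4-enal
Product: 2 (1E)-1-iodo-3,3-dimethylhexa-1,5-diene
Conditions: CrCl2, CHI3, THF, 0 °C → rt
Reagents that add atoms: iodoform, IC(I)I
Why: Takai iodo-olefination of a non-enolisable aldehyde, in which the geminal dichromium reagent adds and eliminates through the less crowded arrangement, should give the E-vinyl iodide (C5=C6) and leave the isolated terminal alkene alone.

Step 2
Reactants: 2 (1E)-1-iodo-3,3-dimethylhexa-1,5-diene; 3 tert-butyldimethyl(prop-2-yn-1-yloxy)silane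
Product: 4 tert-butyl{[(4E)-6,6-dimethylnona-4,8-dien-2-yn-1-yl]oxy}dimethylsilane
Conditions: PdCl2(PPh3)2 (cat.), CuI (cat.), Et3N, THF, rt
Reagents that add atoms: none
Why: Sonogashira coupling of a vinyl iodide with a terminal alkyne proceeds with retention at the sp2 carbon, so the E geometry is kept while C7, C8 and C17 are attached.

Step 3
Reactants: 4 tert-butyl{[(4E)-6,6-dimethylnona-4,8-dien-2-yn-1-yl]oxy}dimethylsilane
Product: 5 tert-butyl{[(2Z,4E)-6,6-dimethylnona-2,4,8-trien-1-yl]oxy}dimethylsilane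
Conditions: Zn dust activated with Cu(OAc)2 and AgNO3, MeOH/H2O (1:1), 40 °C
Reagents that add atoms: none
Why: Zinc-mediated cis-semi-reduction of a conjugated enyne delivers both hydrogens to one face of the triple bond, which should give the Z alkene (C7=C8) without over-reduction and without touching the unconjugated terminal alkene.

Step 4
Reactants: 6 ethyl 3-oxobutanoate
Product: 7 ethyl (2E)-3-{[(trifluoromethyl)sulfonyl]oxy}but-2-enoate
Conditions: Tf2O, aq. Me4NOH, hexanes, 5 °C
Reagents that add atoms: trifluoromethanesulfonic anhydride, O=S(=O)(OS(=O)(=O)C(F)(F)F)C(F)(F)F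
Why: O-sulfonylation of the β-keto ester enolate, where the non-chelating tetramethylammonium counter-ion lets the enolate react in its extended form, should place the triflate trans to the ester (E).

Step 5
Reactants: 5 tert-butyl{[(2Z,4E)-6,6-dimethylnona-2,4,8-trien-1-yl]oxy}dimethylsilane; 7 ethyl (2E)-3-{[(trifluoromethyl)sulfonyl]oxy}but-2-enoate
Product: 9 ethyl (2E,8E,10Z)-12-{[tert-butyl(dimethyl)silyl]oxy}-3,7,7-trimethyldodeca-2,8,10-trienoate, via B-alkyl-9-BBN 8 (not isolated)
Conditions: 9-BBN, THF, 0 °C → rt; then 7, PdCl2(dppf) (cat.), K3PO4, DMF/H2O, rt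
Reagents that add atoms: none
Why: Anti-Markovnikov hydroboration by 9-BBN is far faster at the monosubstituted alkene than at the 1,2-disubstituted diene, and the B-alkyl Suzuki–Miyaura coupling with the E-enol triflate proceeds with retention, which fixes the trisubstituted C9=C10 bond as E.

Step 6
Reactants: 9 ethyl (2E,8E,10Z)-12-{[tert-butyl(dimethyl)silyl]oxy}-3,7,7-trimethyldodeca-2,8,10-trienoate
Product: 10 (2E,8E,10Z)-12-{[tert-butyl(dimethyl)silyl]oxy}-3,7,7-trimethyldodeca-2,8,10-trien-1-ol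
Conditions: i-Bu2AlH, CH2Cl2, −78 °C
Reagents that add atoms: none
Why: Hydride 1,2-reduction of a conjugated ester with i-Bu2AlH gives the allylic alcohol and affects neither the silyl ether nor the diene.

Step 7
Reactants: 10 (2E,8E,10Z)-12-{[tert-butyl(dimethyl)silyl]oxy}-3,7,7-trimethyldodeca-2,8,10-trien-1-ol
Product: 11 (2E,8E,10Z)-12-{[tert-butyl(dimethyl)silyl]oxy}-3,7,7-trimethyldodeca-2,8,10-trienal
Conditions: MnO2, CH2Cl2, rt
Reagents that add atoms: none
Why: Allylic oxidation with MnO2 is neutral and stops at the aldehyde, so the 2E geometry and the Z-diene should survive.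

Step 8
Reactants: 11 (2E,8E,10Z)-12-{[tert-butyl(dimethyl)silyl]oxy}-3,7,7-trimethyldodeca-2,8,10-trienal
Product: 12 (1R,2S,4aR,8aR)-2-({[tert-butyl(dimethyl)silyl]oxy}methyl)-5,5,8a-trimethyl-1,2,4a,5,6,7,8,8a-octahydronaphthalene-1-carbaldehyde
Conditions: (3aS)-1-(2-methylphenyl)-3,3-diphenyltetrahydro-1H,3H-pyrrolo[1,2-c][1,3,2]oxazaborole (20 mol %), Tf2NH (18 mol %), CH2Cl2, −78 → −20 °C
Reagents that add atoms: none
Why: The oxazaborolidinium ion binds the formyl oxygen and lowers the LUMO of the C9=C10 enal, which then adds to the C5=C6–C7=C8 diene in a concerted but asynchronous [4+2] cycloaddition with the C5–C10 bond more advanced. The closest known reaction type is the Lewis-acid- and oxazaborolidinium-catalysed type 1 intramolecular Diels–Alder reaction of 1,7,9-decatrienals to trans-octalins. Ring B closes as the six-membered cycloadduct ring through the bond pair C5–C10 and C8–C9, and ring A closes in the same event in the fused, 6-exo sense because the C1–C4 tether already joins C10 to C5, the gem-dimethyl group at C4 favouring the folded rotamer. Suprafacial addition turns olefin geometry into relative configuration: the E enal places C11 cis to C20 (C9, C10), the E,Z-diene places C17 cis to H5 (C8, C5), and the endo transition state (formyl group under the diene, tether pointing away) gives the trans ring fusion with C11 trans to C17. The absolute configuration comes from the catalyst alone, which must leave the Re face of C9 (Si face of C10) open; by the stacking model the aryl group of the (S)-prolinol-derived catalyst should cover the other face. The step needs endo and facial selectivity and unchanged olefin geometry, which the catalyst-bound E enal and the low temperature (no 1,5-hydrogen shift or isomerisation of the Z-diene) should secure.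

Step 9
Reactants: 12 (1R,2S,4aR,8aR)-2-({[tert-butyl(dimethyl)silyl]oxy}methyl)-5,5,8a-trimethyl-1,2,4a,5,6,7,8,8a-octahydronaphthalene-1-carbaldehyde
Product: 13 tert-butyl{[(1R,2S,4aR,8aS)-1-ethenyl-5,5,8a-trimethyl-1,2,4a,5,6,7,8,8a-octahydronaphthalen-2-yl]methoxy}dimethylsilane
Conditions: Ph3PCH3Br, KN(SiMe3)2, THF, 0 °C → rt
Reagents that add atoms: methyltriphenylphosphonium bromide, C[P+](c1ccccc1)(c1ccccc1)c1ccccc1.[Br-]
Why: Wittig methylenation with the non-stabilised ylide works on hindered aldehydes, and C9 already holds its equatorial, thermodynamically preferred configuration, so the base should not change it.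

Step 10
Reactants: 14 2-(prop-2-yn-1-yloxy)oxane (racemic)
Product: 15 tert-butyl 4-(oxan-2-yloxy)but-2-ynoate (racemic)
Conditions: n-BuLi, THF, −78 °C; then Boc2O, −78 → 0 °C
Reagents that add atoms: di-tert-butyl dicarbonate, CC(C)(C)OC(=O)OC(=O)OC(C)(C)C
Why: Alkoxycarbonylation of the lithium acetylide with Boc2O gives the tert-butyl ynoate (C15 with C14, C13 and C16).

Step 11
Reactants: 15 tert-butyl 4-(oxan-2-yloxy)but-2-ynoate
Product: 16 tert-butyl 4-hydroxybut-2-ynoate
Conditions: PPTS (cat.), MeOH, 40 °C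
Reagents that add atoms: none
Why: Acid-catalysed transacetalisation to methanol removes the tetrahydropyranyl group under conditions too mild to cleave a tert-butyl ester.

Step 12
Reactants: 16 tert-butyl 4-hydroxybut-2-ynoate
Product: 17 tert-butyl (2Z)-4-hydroxy-3-iodobut-2-enoate
Conditions: NaI, AcOH, 70 °C
Reagents that add atoms: sodium iodide, [Na+].[I-]
Why: Conjugate hydroiodination of the ynoate is an anti addition (iodide to C13, proton to C14), which should give the Z-iodide with the hydroxymethyl group trans to the ester, where it cannot lactonise.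

Step 13
Reactants: 13 tert-butyl{[(1R,2S,4aR,8aS)-1-ethenyl-5,5,8a-trimethyl-1,2,4a,5,6,7,8,8a-octahydronaphthalen-2-yl]methoxy}dimethylsilane; 17 tert-butyl (2Z)-4-hydroxy-3-iodobut-2-enoate
Product: 19 tert-butyl (2E)-5-[(1R,2S,4aR,8aS)-2-({[tert-butyl(dimethyl)silyl]oxy}methyl)-5,5,8a-trimethyl-1,2,4a,5,6,7,8,8a-octahydronaphthalen-1-yl]-3-(hydroxymethyl)pent-2-enoate, via B-alkyl-9-BBN 18 (not isolated)
Conditions: 9-BBN, THF, rt → 45 °C; then 17, PdCl2(dppf) (cat.), AsPh3, Cs2CO3, DMF/H2O, rt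
Reagents that add atoms: none
Why: 9-BBN hydroborates only the monosubstituted vinyl group (the ring alkene is cis-disubstituted and flanked by C5 and C8), and B-alkyl Suzuki–Miyaura coupling with the activated β-iodo enoate proceeds with retention, so C12 ends cis to the ester (13E) with the free hydroxyl tolerated.

Step 14
Reactants: 19 tert-butyl (2E)-5-[(1R,2S,4aR,8aS)-2-({[tert-butyl(dimethyl)silyl]oxy}methyl)-5,5,8a-trimethyl-1,2,4a,5,6,7,8,8a-octahydronaphthalen-1-yl]-3-(hydroxymethyl)pent-2-enoate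
Product: 20 tert-butyl (2E)-3-(acetoxymethyl)-5-[(1R,2S,4aR,8aS)-2-({[tert-butyl(dimethyl)silyl]oxy}methyl)-5,5,8a-trimethyl-1,2,4a,5,6,7,8,8a-octahydronaphthalen-1-yl]pent-2-enoate
Conditions: Ac2O, pyridine, DMAP (cat.), CH2Cl2, 0 °C → rt
Reagents that add atoms: acetic anhydride, CC(=O)OC(C)=O
Why: DMAP-catalysed O-acylation of the only free hydroxyl (C16) is routine.

Step 15
Reactants: 20 tert-butyl (2E)-3-(acetoxymethyl)-5-[(1R,2S,4aR,8aS)-2-({[tert-butyl(dimethyl)silyl]oxy}methyl)-5,5,8a-trimethyl-1,2,4a,5,6,7,8,8a-octahydronaphthalen-1-yl]pent-2-enoate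
Product: 21 (2E)-3-(acetoxymethyl)-5-[(1R,2S,4aR,8aS)-2-(hydroxymethyl)-5,5,8a-trimethyl-1,2,4a,5,6,7,8,8a-octahydronaphthalen-1-yl]pent-2-enoic acid
Conditions: TFA/CH2Cl2/H2O (10:20:1), 0 °C → rt
Reagents that add atoms: none
Why: Acidolysis removes the tert-butyl ester by E1-type loss of isobutene and the primary TBS ether by protodesilylation in one operation, whereas the primary acetate, the enoate geometry and the disubstituted ring alkene should be stable to acid at this temperature.

Step 16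
Reactants: 21 (2E)-3-(acetoxymethyl)-5-[(1R,2S,4aR,8aS)-2-(hydroxymethyl)-5,5,8a-trimethyl-1,2,4a,5,6,7,8,8a-octahydronaphthalen-1-yl]pent-2-enoic acid
Product: 23 (1R,2S,4aR,8aS)-1-[(3E)-3-(acetoxymethyl)-4-carboxybut-3-en-1-yl]-5,5,8a-trimethyl-1,2,4a,5,6,7,8,8a-octahydronaphthalene-2-carboxylic acid, via aldehyde acid 22 (not isolated)
Conditions: TEMPO (cat.), PhI(OAc)2, MeCN/H2O (1:1), rt
Reagents that add atoms: water, O
Why: Nitroxyl-catalysed oxidation takes the primary alcohol to the aldehyde and, through its hydrate, on to the acid under nearly neutral conditions that should neither epimerise C8 nor move the C6=C7 bond, and that tolerate the acetate and the free acid.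

Compound list
1 | 2,2-dimethylpent-4-enal | C=CCC(C)(C)C=O | starting material
2 | (1E)-1-iodo-3,3-dimethylhexa-1,5-diene | I/C=C/C(C)(C)CC=C | intermediate
3 | tert-butyldimethyl(prop-2-yn-1-yloxy)silane | C#CCO[Si](C)(C)C(C)(C)C | starting material
4 | tert-butyl{[(4E)-6,6-dimethylnona-4,8-dien-2-yn-1-yl]oxy}dimethylsilane | C=CCC(C)(C)/C=C/C#CCO[Si](C)(C)C(C)(C)C | intermediate
5 | tert-butyl{[(2Z,4E)-6,6-dimethylnona-2,4,8-trien-1-yl]oxy}dimethylsilane | C=CCC(C)(C)/C=C/C=C\CO[Si](C)(C)C(C)(C)C | intermediate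
6 | ethyl 3-oxobutanoate (ethyl acetoacetate) | CCOC(=O)CC(C)=O | starting material
7 | ethyl (2E)-3-{[(trifluoromethyl)sulfonyl]oxy}but-2-enoate | CCOC(=O)/C=C(\C)OS(=O)(=O)C(F)(F)F | intermediate
8 | 9-[(5E,7Z)-9-{[tert-butyl(dimethyl)silyl]oxy}-4,4-dimethylnona-5,7-dien-1-yl]-9-borabicyclo[3.3.1]nonane | CC(C)(C)[Si](C)(C)OC/C=C\C=C\C(C)(C)CCCB1C2CCCC1CCC2 | intermediate (not isolated)
9 | ethyl (2E,8E,10Z)-12-{[tert-butyl(dimethyl)silyl]oxy}-3,7,7-trimethyldodeca-2,8,10-trienoate | CCOC(=O)/C=C(\C)CCCC(C)(C)/C=C/C=C\CO[Si](C)(C)C(C)(C)C | intermediate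
10 | (2E,8E,10Z)-12-{[tert-butyl(dimethyl)silyl]oxy}-3,7,7-trimethyldodeca-2,8,10-trien-1-ol | OC/C=C(\C)CCCC(C)(C)/C=C/C=C\CO[Si](C)(C)C(C)(C)C | intermediate
11 | (2E,8E,10Z)-12-{[tert-butyl(dimethyl)silyl]oxy}-3,7,7-trimethyldodeca-2,8,10-trienal (precursor of the key step) | O=C/C=C(\C)CCCC(C)(C)/C=C/C=C\CO[Si](C)(C)C(C)(C)C | intermediate
12 | (1R,2S,4aR,8aR)-2-({[tert-butyl(dimethyl)silyl]oxy}methyl)-5,5,8a-trimethyl-1,2,4a,5,6,7,8,8a-octahydronaphthalene-1-carbaldehyde (trans-fused; C11 and C20 on one face, H5 and C17 on the other) | O=C[C@@H]1[C@@H](CO[Si](C)(C)C(C)(C)C)C=C[C@@H]2C(C)(C)CCC[C@@]12C | intermediate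
13 | tert-butyl{[(1R,2S,4aR,8aS)-1-ethenyl-5,5,8a-trimethyl-1,2,4a,5,6,7,8,8a-octahydronaphthalen-2-yl]methoxy}dimethylsilane | C=C[C@@H]1[C@@H](CO[Si](C)(C)C(C)(C)C)C=C[C@@H]2C(C)(C)CCC[C@@]12C | intermediate
14 | 2-(prop-2-yn-1-yloxy)oxane (racemic) | C#CCOC1CCCCO1 | starting material
15 | tert-butyl 4-(oxan-2-yloxy)but-2-ynoate (racemic) | CC(C)(C)OC(=O)C#CCOC1CCCCO1 | intermediate
16 | tert-butyl 4-hydroxybut-2-ynoate | CC(C)(C)OC(=O)C#CCO | intermediate
17 | tert-butyl (2Z)-4-hydroxy-3-iodobut-2-enoate | CC(C)(C)OC(=O)/C=C(\I)CO | intermediate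
18 | 9-{2-[(1R,2S,4aR,8aS)-2-({[tert-butyl(dimethyl)silyl]oxy}methyl)-5,5,8a-trimethyl-1,2,4a,5,6,7,8,8a-octahydronaphthalen-1-yl]ethyl}-9-borabicyclo[3.3.1]nonane | C1CCC2CCCC1B2CC[C@@H]3[C@@H](CO[Si](C)(C)C(C)(C)C)C=C[C@@H]4C(C)(C)CCC[C@@]34C | intermediate (not isolated)
19 | tert-butyl (2E)-5-[(1R,2S,4aR,8aS)-2-({[tert-butyl(dimethyl)silyl]oxy}methyl)-5,5,8a-trimethyl-1,2,4a,5,6,7,8,8a-octahydronaphthalen-1-yl]-3-(hydroxymethyl)pent-2-enoate | CC(C)(C)OC(=O)/C=C(/CO)CC[C@@H]1[C@@H](CO[Si](C)(C)C(C)(C)C)C=C[C@@H]2C(C)(C)CCC[C@@]12C | intermediate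
20 | tert-butyl (2E)-3-(acetoxymethyl)-5-[(1R,2S,4aR,8aS)-2-({[tert-butyl(dimethyl)silyl]oxy}methyl)-5,5,8a-trimethyl-1,2,4a,5,6,7,8,8a-octahydronaphthalen-1-yl]pent-2-enoate | CC(=O)OC/C(=C/C(=O)OC(C)(C)C)CC[C@@H]1[C@@H](CO[Si](C)(C)C(C)(C)C)C=C[C@@H]2C(C)(C)CCC[C@@]12C | intermediate
21 | (2E)-3-(acetoxymethyl)-5-[(1R,2S,4aR,8aS)-2-(hydroxymethyl)-5,5,8a-trimethyl-1,2,4a,5,6,7,8,8a-octahydronaphthalen-1-yl]pent-2-enoic acid | CC(=O)OC/C(=C/C(=O)O)CC[C@@H]1[C@@H](CO)C=C[C@@H]2C(C)(C)CCC[C@@]12C | intermediate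
22 | (2E)-3-(acetoxymethyl)-5-[(1R,2S,4aR,8aS)-2-formyl-5,5,8a-trimethyl-1,2,4a,5,6,7,8,8a-octahydronaphthalen-1-yl]pent-2-enoic acid | CC(=O)OC/C(=C/C(=O)O)CC[C@@H]1[C@@H](C=O)C=C[C@@H]2C(C)(C)CCC[C@@]12C | intermediate (not isolated)
23 | (1R,2S,4aR,8aS)-1-[(3E)-3-(acetoxymethyl)-4-carboxybut-3-en-1-yl]-5,5,8a-trimethyl-1,2,4a,5,6,7,8,8a-octahydronaphthalene-2-carboxylic acid (CNP0108723.1) | CC(=O)OC/C(=C/C(=O)O)CC[C@@H]1[C@@H](C(=O)O)C=C[C@@H]2C(C)(C)CCC[C@@]12C | target

Total step count: 16.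
Longest linear sequence: 12 steps (1 → 2 → 4 → 5 → 9 → 10 → 11 → 12 → 13 → 19 → 20 → 21 → 23; steps 1, 2, 3, 5, 6, 7, 8, 9, 13, 14, 15, 16).

Steps most likely to fail

Step 8. The β,β-disubstituted enal is a weak dienophile and the diene must turn its Z substituent inward, so the cycloaddition may be too slow at temperatures where the catalyst still discriminates. The Lewis acid may also isomerise the enal or the Z-diene, or ionise the dienylic silyl ether, and facial selectivity may be poor or of the opposite sense. The developing 1,3-diaxial contact between C20 and the axial methyl on C4 may erode the endo preference. The fallback replaces catalyst control by a covalently bound controller. It sets out from ester 9, which is saponified (LiOH, THF/MeOH/H2O) to the trienoic acid F1. The pivaloyl mixed anhydride of F1 is coupled with lithiated (4R)-4-benzyl-1,3-oxazolidin-2-one to the trienoyl imide F2. Me2AlCl (CH2Cl2, −30 °C) then promotes the auxiliary-directed intramolecular Diels–Alder reaction through the chelated s-cis acyl imide, whose benzyl group covers the Si face of C9, to the cycloadduct imide F3. LiBH4 (THF, H2O, 0 °C) releases the primary alcohol F4 together with the auxiliary, and Dess–Martin oxidation of F4 comes back to the route at aldehyde 12.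

Step 5. Hydroxide may attack the β-carbon of triflate 7 and destroy it faster than the alkyl group moves from boron to palladium, and protodeboronation may compete. The fallback is a base-free coupling through zinc. It sets out from triene 5, which is hydroborated as before, and the borane 8 is oxidised (NaOH, H2O2) to the primary alcohol F5. I2, PPh3 and imidazole convert F5 into the primary iodide F6, and zinc insertion (Zn dust, LiCl, THF) gives the alkylzinc iodide F7. Negishi coupling of F7 with 7 (Pd(PPh3)4 (cat.), THF, rt), again with retention, comes back at ester 9.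

Step 16. At the stage of the β,γ-unsaturated aldehyde 22, C8 may epimerise or the C6=C7 bond may move into conjugation, and the oxoammonium species may attack the ring alkene. The fallback changes the order of events and the oxidant. It sets out from 20, where HF·pyridine (THF/pyridine, 0 °C) removes only the silyl group to give the hydroxy ester F8. Buffered Dess–Martin oxidation (NaHCO3, CH2Cl2) gives the isolated aldehyde F9. Pinnick oxidation (NaClO2, NaH2PO4, 2-methylbut-2-ene, t-BuOH/H2O) gives the mono acid F10, and TFA/CH2Cl2 cleaves the tert-butyl ester of F10 to come back at target 23.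

Further compounds
F1 | step 8 | (2E,8E,10Z)-12-{[tert-butyl(dimethyl)silyl]oxy}-3,7,7-trimethyldodeca-2,8,10-trienoic acid | OC(=O)/C=C(\C)CCCC(C)(C)/C=C/C=C\CO[Si](C)(C)C(C)(C)C
F2 | step 8 | (4R)-4-benzyl-3-[(2E,8E,10Z)-12-{[tert-butyl(dimethyl)silyl]oxy}-3,7,7-trimethyldodeca-2,8,10-trienoyl]-1,3-oxazolidin-2-one | O=C1OC[C@@H](Cc2ccccc2)N1C(=O)/C=C(\C)CCCC(C)(C)/C=C/C=C\CO[Si](C)(C)C(C)(C)C
F3 | step 8 | (4R)-4-benzyl-3-{[(1R,2S,4aR,8aR)-2-({[tert-butyl(dimethyl)silyl]oxy}methyl)-5,5,8a-trimethyl-1,2,4a,5,6,7,8,8a-octahydronaphthalen-1-yl]carbonyl}-1,3-oxazolidin-2-one | O=C1OC[C@@H](Cc2ccccc2)N1C(=O)[C@@H]3[C@@H](CO[Si](C)(C)C(C)(C)C)C=C[C@@H]4C(C)(C)CCC[C@@]34C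
F4 | step 8 | [(1R,2S,4aR,8aR)-2-({[tert-butyl(dimethyl)silyl]oxy}methyl)-5,5,8a-trimethyl-1,2,4a,5,6,7,8,8a-octahydronaphthalen-1-yl]methanol | OC[C@@H]1[C@@H](CO[Si](C)(C)C(C)(C)C)C=C[C@@H]2C(C)(C)CCC[C@@]12C
F5 | step 5 | (5E,7Z)-9-{[tert-butyl(dimethyl)silyl]oxy}-4,4-dimethylnona-5,7-dien-1-ol | OCCCC(C)(C)/C=C/C=C\CO[Si](C)(C)C(C)(C)C
F6 | step 5 | tert-butyl{[(2Z,4E)-9-iodo-6,6-dimethylnona-2,4-dien-1-yl]oxy}dimethylsilane | ICCCC(C)(C)/C=C/C=C\CO[Si](C)(C)C(C)(C)C
F7 | step 5 | [(5E,7Z)-9-{[tert-butyl(dimethyl)silyl]oxy}-4,4-dimethylnona-5,7-dien-1-yl]zinc iodide | I[Zn]CCCC(C)(C)/C=C/C=C\CO[Si](C)(C)C(C)(C)C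
F8 | step 16 | tert-butyl (2E)-3-(acetoxymethyl)-5-[(1R,2S,4aR,8aS)-2-(hydroxymethyl)-5,5,8a-trimethyl-1,2,4a,5,6,7,8,8a-octahydronaphthalen-1-yl]pent-2-enoate | CC(=O)OC/C(=C/C(=O)OC(C)(C)C)CC[C@@H]1[C@@H](CO)C=C[C@@H]2C(C)(C)CCC[C@@]12C
F9 | step 16 | tert-butyl (2E)-3-(acetoxymethyl)-5-[(1R,2S,4aR,8aS)-2-formyl-5,5,8a-trimethyl-1,2,4a,5,6,7,8,8a-octahydronaphthalen-1-yl]pent-2-enoate | CC(=O)OC/C(=C/C(=O)OC(C)(C)C)CC[C@@H]1[C@@H](C=O)C=C[C@@H]2C(C)(C)CCC[C@@]12C
F10 | step 16 | (1R,2S,4aR,8aS)-1-[(3E)-3-(acetoxymethyl)-5-tert-butoxy-5-oxopent-3-en-1-yl]-5,5,8a-trimethyl-1,2,4a,5,6,7,8,8a-octahydronaphthalene-2-carboxylic acid | CC(=O)OC/C(=C/C(=O)OC(C)(C)C)CC[C@@H]1[C@@H](C(=O)O)C=C[C@@H]2C(C)(C)CCC[C@@]12C
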